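**Retrosynthetic overview**

1. Target 39 ⇒ global desilylation and C6–O acylation of macrocyclic allylic alcohol 30 with the (Z)-acid 36 (from but-2-yne-1,4-diol by trans-hydroalumination/iodination and carbonylation).
2. 30 ⇒ C5–C6 disconnection: intramolecular Ni/Cr iodoalkene–aldehyde coupling of seco-aldehyde 28. Enabling feature: C6 is a secondary allylic carbinol between the trisubstituted C4=C5 olefin and C7 of the trans-fused γ-lactone ring (C7–C8–O–C12–C11), so the ten-membered carbocycle (C1–C10) opens to an (E)-iodoalkene and a lactone-bound aldehyde.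
3. 28 ⇒ Evans syn-aldol of succinate imide 17 with aldehyde 13 (sets C7 and C8, lactonises), then auxiliary reduction, α-methylenation at C11 and oxidation at C6.
4. 13 ⇒ (S)-citronellal (C8–C10, C14, C1–C3; brings C10) + 3-(trimethylsilyl)propargyl alcohol (C4, C5, C15) by Cu-catalysed anti-carbomagnesiation and iododesilylation.
5. Ring order: γ-lactone first (step 9), ten-membered carbocycle second (step 15).

Key step: step 15

Remark: germacrane numbering is used for the skeleton (ring C1–C10, C14 = methyl on C10, C15 = hydroxymethyl on C4, lactone carbons C11–C13); the C4=C5 bond is cis within the ring (E by CIP) and the side-chain enoate is Z.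

**Route**

Step 1
Reactants: 1 (S)-citronellal
Product: 2 (6S)-8,8-dimethoxy-2,6-dimethyloct-2-ene
Conditions: HC(OMe)3, MeOH, PPTS (cat.), rt
Reagents that add atoms: trimethyl orthoformate, COC(OC)OC
Why: Acid-catalysed acetalisation with an orthoester as water scavenger should mask C8 at the aldehyde oxidation level without touching the C10 stereocentre, which comes from the chiral pool.

Step 2
Reactants: 2 (6S)-8,8-dimethoxy-2,6-dimethyloct-2-ene
Product: 3 (4S)-6,6-dimethoxy-4-methylhexan-1-ol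
Conditions: O3, CH2Cl2/MeOH, −78 °C; then NaBH4, −78 → 0 °C
Reagents that add atoms: ozone, [O-][O+]=O
Why: Ozonolysis of the trisubstituted olefin with reductive work-up should excise the isopropylidene carbon and leave C3 as a primary alcohol, the acetal being inert.

Step 3
Reactants: 3 (4S)-6,6-dimethoxy-4-methylhexan-1-ol
Product: 4 (3S)-6-bromo-1,1-dimethoxy-3-methylhexane
Conditions: CBr4, PPh3, 2,6-lutidine, CH2Cl2, 0 °C
Reagents that add atoms: carbon tetrabromide, BrC(Br)(Br)Br
Why: The Appel reaction should convert the primary alcohol into the bromide under buffered conditions that spare the acetal.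

Step 4
Reactants: 4 (3S)-6-bromo-1,1-dimethoxy-3-methylhexane; 5 3-(trimethylsilyl)prop-2-yn-1-ol
Product: 9 (2E)-2-[(4S)-6,6-dimethoxy-4-methylhexyl]-3-(trimethylsilyl)prop-2-en-1-ol, via Grignard reagent 6 (not isolated), via chloromagnesium alkoxide 7 (not isolated), via oxamagnesacycle 8 (not isolated)
Conditions: Mg, THF, 40 °C (4 → 6); 5, i-PrMgCl (1.0 equiv), THF, 0 °C (→ 7); CuI (10 mol%), 6, THF/Et2O, 0 °C → reflux; aq. NH4Cl
Reagents that add atoms: none
Why: Cu-catalysed anti-carbomagnesiation of the propargylic alkoxide (Duboudin type) should deliver the alkyl group to C4 and magnesium to the silyl-bearing C5 inside a five-membered O–Mg chelate, so that protonation leaves silicon cis to the new chain and trans to C15, which fixes the ring-cis C4=C5 geometry.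

Step 5
Reactants: 9 (2E)-2-[(4S)-6,6-dimethoxy-4-methylhexyl]-3-(trimethylsilyl)prop-2-en-1-ol
Product: 10 tert-butyl({(2E)-2-[(4S)-6,6-dimethoxy-4-methylhexyl]-3-(trimethylsilyl)prop-2-en-1-yl}oxy)dimethylsilane
Conditions: TBSCl, imidazole, CH2Cl2, rt
Reagents that add atoms: tert-butyldimethylsilyl chloride, CC(C)(C)[Si](C)(C)Cl
Why: Standard silylation should protect the C15 hydroxyl for the rest of the route.

Step 6
Reactants: 10 tert-butyl({(2E)-2-[(4S)-6,6-dimethoxy-4-methylhexyl]-3-(trimethylsilyl)prop-2-en-1-yl}oxy)dimethylsilane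
Product: 11 tert-butyl({(2E)-2-[(4S)-6,6-dimethoxy-4-methylhexyl]-3-iodoprop-2-en-1-yl}oxy)dimethylsilane
Conditions: NIS, 2,6-lutidine, (CF3)2CHOH, 0 °C
Reagents that add atoms: N-iodosuccinimide, O=C1CCC(=O)N1I
Why: Electrophilic ipso-iododesilylation of the vinylsilane in hexafluoroisopropanol should proceed with retention and give the (E)-iodoalkene with iodine cis to the C3 chain.

Step 7
Reactants: 11 tert-butyl({(2E)-2-[(4S)-6,6-dimethoxy-4-methylhexyl]-3-iodoprop-2-en-1-yl}oxy)dimethylsilane
Product: 13 (3S,7E)-7-({[tert-butyl(dimethyl)silyl]oxy}methyl)-8-iodo-3-methyloct-7-enal, via collidinium salt 12 (not isolated)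
Conditions: TESOTf, 2,4,6-collidine, CH2Cl2, 0 °C; then H2O
Reagents that add atoms: water, O
Why: Silyl triflate/collidine activation of the dimethyl acetal followed by hydrolysis of the pyridinium adduct should release the C8 aldehyde under non-acidic conditions that leave the allylic TBS ether and the iodoalkene intact.

Step 8
Reactants: 14 (4S)-4-benzyl-1,3-oxazolidin-2-one; 15 methyl 4-chloro-4-oxobutanoate
Product: 17 methyl 4-[(4S)-4-benzyl-2-oxo-1,3-oxazolidin-3-yl]-4-oxobutanoate, via N-lithio oxazolidinone 16 (not isolated)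
Conditions: n-BuLi, THF, −78 °C; then 15, −78 → 0 °C
Reagents that add atoms: none
Why: N-Acylation of the lithiated Evans auxiliary with the succinic half-ester chloride should give the imide that carries C6, C7, C11 and C12.

Step 9
Reactants: 17 methyl 4-[(4S)-4-benzyl-2-oxo-1,3-oxazolidin-3-yl]-4-oxobutanoate; 13 (3S,7E)-7-({[tert-butyl(dimethyl)silyl]oxy}methyl)-8-iodo-3-methyloct-7-enal
Product: 20 (4S)-4-benzyl-3-{[(2R,3S)-2-[(2S,6E)-6-({[tert-butyl(dimethyl)silyl]oxy}methyl)-7-iodo-2-methylhept-6-en-1-yl]-5-oxooxolan-3-yl]carbonyl}-1,3-oxazolidin-2-one, via boron enolate 18 (not isolated), via aldol adduct 19 (not isolated)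
Conditions: Bu2BOTf, i-Pr2NEt, CH2Cl2, 0 °C; 13, −78 → 0 °C; pH 7 buffer, MeOH, H2O2; then PPTS (cat.), CH2Cl2, rt
Reagents that add atoms: none
Why: The Evans syn-aldol reaction of the (Z)-boron enolate through a Zimmerman–Traxler chair, with the face set by the (4S)-benzyl auxiliary, should set C7 and C8 (2S,3R adduct), and lactonisation of the C8 hydroxyl onto the methyl ester should then give the trans-β,γ-disubstituted γ-lactone.

Step 10
Reactants: 20 the lactone imide of step 9
Product: 21 (4R,5R)-5-[(2S,6E)-6-({[tert-butyl(dimethyl)silyl]oxy}methyl)-7-iodo-2-methylhept-6-en-1-yl]-4-(hydroxymethyl)oxolan-2-one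
Conditions: NaBH4, THF/H2O (4:1), 0 °C → rt
Reagents that add atoms: none
Why: Borohydride in aqueous THF should reduce the exocyclic imide carbonyl to the C6 primary alcohol and release the auxiliary while leaving the γ-lactone untouched.

Step 11
Reactants: 21 the hydroxymethyl lactone of step 10
Product: 22 (4R,5R)-5-[(2S,6E)-6-({[tert-butyl(dimethyl)silyl]oxy}methyl)-7-iodo-2-methylhept-6-en-1-yl]-4-{[(triethylsilyl)oxy]methyl}oxolan-2-one
Conditions: TESCl, imidazole, CH2Cl2, 0 °C
Reagents that add atoms: chlorotriethylsilane, CC[Si](Cl)(CC)CC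
Why: A triethylsilyl ether should protect the C6 hydroxyl during enolate chemistry and can later be removed in the presence of the TBS ether.

Step 12
Reactants: 22 the TES-protected lactone of step 11
Product: 26 (4R,5R)-5-[(2S,6E)-6-({[tert-butyl(dimethyl)silyl]oxy}methyl)-7-iodo-2-methylhept-6-en-1-yl]-3-methylidene-4-{[(triethylsilyl)oxy]methyl}oxolan-2-one, via lithium enolate 23 (not isolated), via Mannich base 24 (not isolated), via methiodide 25 (not isolated)
Conditions: LiHMDS, THF, −78 °C; CH2=NMe2+ I−, −78 → 0 °C; then MeI, MeOH, rt; then aq. NaHCO3, CH2Cl2, rt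
Reagents that add atoms: Eschenmoser's salt (N,N-dimethylmethyleneiminium iodide), C=[N+](C)C.[I-]
Why: Mannich alkylation of the lactone enolate at C11 followed by quaternisation and mild base elimination (Eschenmoser methylenation) should install the exocyclic C11=C13 olefin, LiHMDS being too weak to metalate the iodoalkene.

Step 13
Reactants: 26 the TES-protected α-methylene lactone of step 12
Product: 27 (4R,5R)-5-[(2S,6E)-6-({[tert-butyl(dimethyl)silyl]oxy}methyl)-7-iodo-2-methylhept-6-en-1-yl]-4-(hydroxymethyl)-3-methylideneoxolan-2-one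
Conditions: PPTS (cat.), MeOH/CH2Cl2, 0 °C
Reagents that add atoms: none
Why: Mild acidic methanolysis should cleave the primary TES ether much faster than the primary allylic TBS ether.

Step 14
Reactants: 27 the α-methylene lactone alcohol of step 13
Product: 28 (2R,3S)-2-[(2S,6E)-6-({[tert-butyl(dimethyl)silyl]oxy}methyl)-7-iodo-2-methylhept-6-en-1-yl]-4-methylidene-5-oxooxolane-3-carbaldehyde
Conditions: Dess–Martin periodinane, NaHCO3, CH2Cl2, 0 °C; filtered and used at once
Reagents that add atoms: none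
Why: Buffered Dess–Martin oxidation should give the C6 aldehyde under near-neutral conditions, which matters because C7–H is both α to the aldehyde and allylic to the acrylate.

Step 15
Reactants: 28 the seco-aldehyde of step 14
Product: 30 (3aR,4R,5E,10S,11aR)-6-({[tert-butyl(dimethyl)silyl]oxy}methyl)-4-hydroxy-10-methyl-3-methylidene-3a,4,7,8,9,10,11,11a-octahydrocyclodeca[b]furan-2(3H)-one (germacrane numbering 6R,7R,8R,10S), via alkenylchromium species 29 (not isolated)
Conditions: CrCl2 (10 equiv), NiCl2 (0.1 equiv), degassed DMSO, rt, syringe-pump addition of 28 to ca. 2 mM; aq. sodium serinate work-up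
Reagents that add atoms: none
Why: Ni(0), formed from NiCl2 by Cr(II), should insert into the C5–I bond, transmetalate to Cr(III) with retention of olefin geometry and the resulting alkenylchromium 29 should add to the C6 aldehyde (intramolecular Nozaki–Hiyama–Kishi reaction, the closest precedent being Ni/Cr macrocyclisations of iodoalkene aldehydes to 9–12-membered rings). The ten-membered carbocycle is closed in a 10-exo-trig mode, the carbonyl oxygen becoming the exocyclic C6 hydroxyl. The only new stereocentre, C6, is controlled by C7: attack anti to the sp2 carbon C11 (Felkin–Anh with C11 as the perpendicular group) and 1,3-anti to the C8 lactone oxygen both point to 6R. The step needs chemoselectivity for the aldehyde over the lactone and the exocyclic acrylate, which the weakly basic, oxophilic organochromium reagent secures. It also needs cyclisation to outrun oligomerisation, which the trans-lactone (C7–C8 holding the formyl and C9 arms as a turn), the ring-cis geometry already present in the iodide and slow addition at high dilution should secure. The neutral medium should avoid enolisation of the doubly activated C7–H.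

Step 16
Reactants: 31 but-2-yne-1,4-diol
Product: 33 (2Z)-2-iodobut-2-ene-1,4-diol, via alkenylaluminate 32 (not isolated)
Conditions: Red-Al, THF, 0 °C → rt; then I2, THF, −78 °C
Reagents that add atoms: iodine, II
Why: Alkoxide-directed trans-hydroalumination of the propargylic diol places aluminium cis to the chelating CH2O group, and iodinolysis with retention should give the Z-iodoalkene.

Step 17
Reactants: 33 (2Z)-2-iodobut-2-ene-1,4-diol
Product: 34 (2Z)-1,4-bis{[tert-butyl(dimethyl)silyl]oxy}-2-iodobut-2-ene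
Conditions: TBSCl, imidazole, DMF, rt
Reagents that add atoms: tert-butyldimethylsilyl chloride, CC(C)(C)[Si](C)(C)Cl
Why: Bis-silylation should block both hydroxyls so that the later Z-acid cannot close to a butenolide.

Step 18
Reactants: 34 (2Z)-1,4-bis{[tert-butyl(dimethyl)silyl]oxy}-2-iodobut-2-ene
Product: 35 methyl (2Z)-4-{[tert-butyl(dimethyl)silyl]oxy}-2-({[tert-butyl(dimethyl)silyl]oxy}methyl)but-2-enoate
Conditions: PdCl2(PPh3)2 (cat.), CO (1 atm), Et3N, MeOH/DMF, 60 °C
Reagents that add atoms: carbon monoxide, [C-]#[O+]; methanol, CO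
Why: Pd-catalysed methoxycarbonylation of the iodoalkene proceeds with retention, so the ester should end up cis to the γ-silyloxymethyl group (Z).

Step 19
Reactants: 35 the methyl ester of step 18
Product: 36 (2Z)-4-{[tert-butyl(dimethyl)silyl]oxy}-2-({[tert-butyl(dimethyl)silyl]oxy}methyl)but-2-enoic acid
Conditions: LiOH, THF/MeOH/H2O, rt; dil. HCl to pH 4, 0 °C
Reagents that add atoms: lithium hydroxide, [Li+].[OH-]
Why: Saponification should free the acid while the primary TBS ethers survive and keep the Z-acid from lactonising.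

Step 20
Reactants: 36 the (Z)-acid of step 19; 30 the macrocyclic alcohol of step 15
Product: 38 (3aS,4R,5E,10S,11aR)-6-({[tert-butyl(dimethyl)silyl]oxy}methyl)-10-methyl-3-methylidene-2-oxo-2,3,3a,4,7,8,9,10,11,11a-decahydrocyclodeca[b]furan-4-yl (2Z)-4-{[tert-butyl(dimethyl)silyl]oxy}-2-({[tert-butyl(dimethyl)silyl]oxy}methyl)but-2-enoate, via mixed anhydride 37 (not isolated)
Conditions: 2,4,6-trichlorobenzoyl chloride, Et3N, toluene, rt; then 30, toluene, 70 °C (no DMAP)
Reagents that add atoms: none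
Why: Yamaguchi-type mixed-anhydride esterification without a nucleophilic catalyst, as used for angelate esters, should acylate the hindered C6 allylic alcohol with retention at C6 and without Z→E isomerisation of the enoate.

Step 21
Reactants: 38 the tris-TBS ester of step 20
Product: 39 target, (3aS,4R,5E,10S,11aR)-6-(hydroxymethyl)-10-methyl-3-methylidene-2-oxo-2,3,3a,4,7,8,9,10,11,11a-decahydrocyclodeca[b]furan-4-yl (2Z)-4-hydroxy-2-(hydroxymethyl)but-2-enoate
Conditions: HF·pyridine, pyridine, THF, 0 °C → rt; cold NaHCO3 work-up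
Reagents that add atoms: none
Why: Buffered fluoride-mediated desilylation should remove the three primary TBS ethers without base, so that the α-methylene lactone, the C6 ester and the Z-γ-hydroxy enoate are preserved.

**Compound list**

1 | (S)-citronellal, (3S)-3,7-dimethyloct-6-enal | O=CC[C@@H](C)CCC=C(C)C | starting material
2 | (6S)-8,8-dimethoxy-2,6-dimethyloct-2-ene | COC(OC)C[C@@H](C)CCC=C(C)C | intermediate
3 | (4S)-6,6-dimethoxy-4-methylhexan-1-ol | COC(OC)C[C@@H](C)CCCO | intermediate
4 | (3S)-6-bromo-1,1-dimethoxy-3-methylhexane | COC(OC)C[C@@H](C)CCCBr | intermediate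
5 | 3-(trimethylsilyl)prop-2-yn-1-ol | C[Si](C)(C)C#CCO | starting material
6 | [(4S)-6,6-dimethoxy-4-methylhexyl]magnesium bromide | COC(OC)C[C@@H](C)CCC[Mg]Br | intermediate (not isolated)
7 | chloromagnesium 3-(trimethylsilyl)prop-2-yn-1-olate | C[Si](C)(C)C#CCO[Mg]Cl | intermediate (not isolated)
8 | 4-[(4S)-6,6-dimethoxy-4-methylhexyl]-3-(trimethylsilyl)-2,5-dihydro-1,2-oxamagnesole | COC(OC)C[C@@H](C)CCCC1=C([Si](C)(C)C)[Mg]OC1 | intermediate (not isolated)
9 | (2E)-2-[(4S)-6,6-dimethoxy-4-methylhexyl]-3-(trimethylsilyl)prop-2-en-1-ol | COC(OC)C[C@@H](C)CCC/C(CO)=C\[Si](C)(C)C | intermediate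
10 | tert-butyl({(2E)-2-[(4S)-6,6-dimethoxy-4-methylhexyl]-3-(trimethylsilyl)prop-2-en-1-yl}oxy)dimethylsilane | COC(OC)C[C@@H](C)CCC/C(CO[Si](C)(C)C(C)(C)C)=C\[Si](C)(C)C | intermediate
11 | tert-butyl({(2E)-2-[(4S)-6,6-dimethoxy-4-methylhexyl]-3-iodoprop-2-en-1-yl}oxy)dimethylsilane | COC(OC)C[C@@H](C)CCC/C(CO[Si](C)(C)C(C)(C)C)=C\I | intermediate
12 | 1-(1-methoxyalkyl)-2,4,6-trimethylpyridinium triflate derived from 11 (mixture at the N,O-acetal carbon) | COC(C[C@@H](C)CCC/C(CO[Si](C)(C)C(C)(C)C)=C\I)[n+]1c(C)cc(C)cc1C.[O-]S(=O)(=O)C(F)(F)F | intermediate (not isolated)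
13 | (3S,7E)-7-({[tert-butyl(dimethyl)silyl]oxy}methyl)-8-iodo-3-methyloct-7-enal | O=CC[C@@H](C)CCC/C(CO[Si](C)(C)C(C)(C)C)=C\I | intermediate
14 | (4S)-4-benzyl-1,3-oxazolidin-2-one | O=C1N[C@@H](Cc2ccccc2)CO1 | starting material
15 | methyl 4-chloro-4-oxobutanoate | COC(=O)CCC(Cl)=O | starting material
16 | N-lithio (4S)-4-benzyl-1,3-oxazolidin-2-one | [Li]N1[C@@H](Cc2ccccc2)COC1=O | intermediate (not isolated)
17 | methyl 4-[(4S)-4-benzyl-2-oxo-1,3-oxazolidin-3-yl]-4-oxobutanoate | COC(=O)CCC(=O)N1[C@@H](Cc2ccccc2)COC1=O | intermediate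
18 | (Z)-dibutylboron enolate of 17 | COC(=O)C/C=C(\OB(CCCC)CCCC)N1[C@@H](Cc2ccccc2)COC1=O | intermediate (not isolated)
19 | syn-aldol adduct, methyl (3S,4R)-3-{[(4S)-4-benzyl-2-oxo-1,3-oxazolidin-3-yl]carbonyl}-4-hydroxy-alkanoate bearing the C9–C5 chain | COC(=O)C[C@H](C(=O)N1[C@@H](Cc2ccccc2)COC1=O)[C@H](O)C[C@@H](C)CCC/C(CO[Si](C)(C)C(C)(C)C)=C\I | intermediate (not isolated)
20 | (4S)-4-benzyl-3-{[(2R,3S)-2-[(2S,6E)-6-({[tert-butyl(dimethyl)silyl]oxy}methyl)-7-iodo-2-methylhept-6-en-1-yl]-5-oxooxolan-3-yl]carbonyl}-1,3-oxazolidin-2-one | O=C1C[C@H](C(=O)N2[C@@H](Cc3ccccc3)COC2=O)[C@@H](C[C@@H](C)CCC/C(CO[Si](C)(C)C(C)(C)C)=C\I)O1 | intermediate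
21 | (4R,5R)-5-[(2S,6E)-6-({[tert-butyl(dimethyl)silyl]oxy}methyl)-7-iodo-2-methylhept-6-en-1-yl]-4-(hydroxymethyl)oxolan-2-one | O=C1C[C@H](CO)[C@@H](C[C@@H](C)CCC/C(CO[Si](C)(C)C(C)(C)C)=C\I)O1 | intermediate
22 | (4R,5R)-5-[(2S,6E)-6-({[tert-butyl(dimethyl)silyl]oxy}methyl)-7-iodo-2-methylhept-6-en-1-yl]-4-{[(triethylsilyl)oxy]methyl}oxolan-2-one | O=C1C[C@H](CO[Si](CC)(CC)CC)[C@@H](C[C@@H](C)CCC/C(CO[Si](C)(C)C(C)(C)C)=C\I)O1 | intermediate
23 | lithium enolate of 22 | [Li]OC1=C[C@H](CO[Si](CC)(CC)CC)[C@@H](C[C@@H](C)CCC/C(CO[Si](C)(C)C(C)(C)C)=C\I)O1 | intermediate (not isolated)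
24 | 3-[(dimethylamino)methyl] lactone (Mannich base, mixture at C11) | O=C1C(CN(C)C)[C@H](CO[Si](CC)(CC)CC)[C@@H](C[C@@H](C)CCC/C(CO[Si](C)(C)C(C)(C)C)=C\I)O1 | intermediate (not isolated)
25 | trimethylammonium iodide of 24 | O=C1C(C[N+](C)(C)C)[C@H](CO[Si](CC)(CC)CC)[C@@H](C[C@@H](C)CCC/C(CO[Si](C)(C)C(C)(C)C)=C\I)O1.[I-] | intermediate (not isolated)
26 | (4R,5R)-5-[(2S,6E)-6-({[tert-butyl(dimethyl)silyl]oxy}methyl)-7-iodo-2-methylhept-6-en-1-yl]-3-methylidene-4-{[(triethylsilyl)oxy]methyl}oxolan-2-one | C=C1C(=O)O[C@H](C[C@@H](C)CCC/C(CO[Si](C)(C)C(C)(C)C)=C\I)[C@H]1CO[Si](CC)(CC)CC | intermediate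
27 | (4R,5R)-5-[(2S,6E)-6-({[tert-butyl(dimethyl)silyl]oxy}methyl)-7-iodo-2-methylhept-6-en-1-yl]-4-(hydroxymethyl)-3-methylideneoxolan-2-one | C=C1C(=O)O[C@H](C[C@@H](C)CCC/C(CO[Si](C)(C)C(C)(C)C)=C\I)[C@H]1CO | intermediate
28 | (2R,3S)-2-[(2S,6E)-6-({[tert-butyl(dimethyl)silyl]oxy}methyl)-7-iodo-2-methylhept-6-en-1-yl]-4-methylidene-5-oxooxolane-3-carbaldehyde | C=C1C(=O)O[C@H](C[C@@H](C)CCC/C(CO[Si](C)(C)C(C)(C)C)=C\I)[C@H]1C=O | intermediate
29 | alkenylchromium(III) dichloride derived from 28 (Cr in place of I) | C=C1C(=O)O[C@H](C[C@@H](C)CCC/C(CO[Si](C)(C)C(C)(C)C)=C\[Cr](Cl)Cl)[C@H]1C=O | intermediate (not isolated)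
30 | (3aR,4R,5E,10S,11aR)-6-({[tert-butyl(dimethyl)silyl]oxy}methyl)-4-hydroxy-10-methyl-3-methylidene-3a,4,7,8,9,10,11,11a-octahydrocyclodeca[b]furan-2(3H)-one | C=C1C(=O)O[C@@H]2C[C@@H](C)CCC/C(CO[Si](C)(C)C(C)(C)C)=C\[C@@H](O)[C@@H]12 | intermediate
31 | but-2-yne-1,4-diol | OCC#CCO | starting material
32 | cyclic alkenylaluminate from trans-hydroalumination of 31 (representative monomeric form, disodium salt) | [Na+].[Na+].COCCO[Al-]1(OCCOC)OCC=C1C[O-] | intermediate (not isolated)
33 | (2Z)-2-iodobut-2-ene-1,4-diol | OC/C=C(\I)CO | intermediate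
34 | (2Z)-1,4-bis{[tert-butyl(dimethyl)silyl]oxy}-2-iodobut-2-ene | CC(C)(C)[Si](C)(C)OC/C=C(\I)CO[Si](C)(C)C(C)(C)C | intermediate
35 | methyl (2Z)-4-{[tert-butyl(dimethyl)silyl]oxy}-2-({[tert-butyl(dimethyl)silyl]oxy}methyl)but-2-enoate | COC(=O)/C(CO[Si](C)(C)C(C)(C)C)=C\CO[Si](C)(C)C(C)(C)C | intermediate
36 | (2Z)-4-{[tert-butyl(dimethyl)silyl]oxy}-2-({[tert-butyl(dimethyl)silyl]oxy}methyl)but-2-enoic acid | OC(=O)/C(CO[Si](C)(C)C(C)(C)C)=C\CO[Si](C)(C)C(C)(C)C | intermediate
37 | mixed anhydride of 36 with 2,4,6-trichlorobenzoic acid | O=C(OC(=O)c1c(Cl)cc(Cl)cc1Cl)/C(CO[Si](C)(C)C(C)(C)C)=C\CO[Si](C)(C)C(C)(C)C | intermediate (not isolated)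
38 | (3aS,4R,5E,10S,11aR)-6-({[tert-butyl(dimethyl)silyl]oxy}methyl)-10-methyl-3-methylidene-2-oxo-2,3,3a,4,7,8,9,10,11,11a-decahydrocyclodeca[b]furan-4-yl (2Z)-4-{[tert-butyl(dimethyl)silyl]oxy}-2-({[tert-butyl(dimethyl)silyl]oxy}methyl)but-2-enoate | C=C1C(=O)O[C@@H]2C[C@@H](C)CCC/C(CO[Si](C)(C)C(C)(C)C)=C\[C@@H](OC(=O)/C(=C\CO[Si](C)(C)C(C)(C)C)CO[Si](C)(C)C(C)(C)C)[C@@H]12 | intermediate
39 | (3aS,4R,5E,10S,11aR)-6-(hydroxymethyl)-10-methyl-3-methylidene-2-oxo-2,3,3a,4,7,8,9,10,11,11a-decahydrocyclodeca[b]furan-4-yl (2Z)-4-hydroxy-2-(hydroxymethyl)but-2-enoate (CNP0131216.1) | C=C1C(=O)O[C@@H]2C[C@@H](C)CCC/C(CO)=C\[C@@H](OC(=O)/C(=C\CO)CO)[C@@H]12 | target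

**Totals**

Total step count: 21. Longest linear sequence: 16 steps (1–7, 9–15, 20, 21).

**Steps most likely to fail**

1. Step 15 (macrocyclisation). The risk is poor facial selectivity at C6: strain in the ten-membered transition state may override the Felkin/1,3-anti bias, so that the C6 epimer predominates. Intermolecular coupling is a second drain. The fallback sets out from 28 and changes how C6 is set. The cyclisation is run as before and the 6-epimeric macrocyclic alcohol F1 is taken on. It is esterified directly with acid 36 under Mitsunobu conditions (PPh3, DIAD, toluene, 0 °C), so the ester is installed by SN2 inversion at C6. This comes back to the route at 38.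

2. Step 4 (anti-carbomagnesiation). The risk is slow or poorly regioselective addition of the primary alkyl Grignard reagent to the hindered silylalkyne, with Wurtz coupling and protonation consuming the chiral chain. The fallback sets out from 4 and builds the same olefin by cross-coupling. Commercial tert-butyldimethyl(prop-2-yn-1-yloxy)silane undergoes Pd(PPh3)4-catalysed cis-silylstannation with Me3Si–SnBu3 to the (Z)-silylstannane F2. Iododestannylation (I2, CH2Cl2, 0 °C) gives the 2-iodo-3-silyl allyl ether F3 with iodine cis to silicon. Bromide 4 is converted with Zn/LiCl in THF into the alkylzinc bromide F4. Negishi coupling of F3 with F4 (PdCl2(dppf), THF, 50 °C) proceeds with retention and comes back to the route at 10.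

3. Step 20 (esterification). The risk is Z→E isomerisation of the activated acid, its cyclisation to a butenolide with loss of a silyl group, or base-induced translactonisation of 30 before acylation. The fallback sets out from 34 and 30 and avoids any free activated acid. Pd-catalysed alkoxycarbonylation of iodoalkene 34 with alcohol 30 as the nucleophile (Pd2(dba)3/Xantphos, CO, Et3N, toluene, 60 °C) forms the acylpalladium with retained geometry and gives the ester directly. It makes no new compound (F0) and comes back to the route at 38.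

**Further compounds**

F1 | step 15 | (3aR,4S,5E,10S,11aR)-6-({[tert-butyl(dimethyl)silyl]oxy}methyl)-4-hydroxy-10-methyl-3-methylidene-3a,4,7,8,9,10,11,11a-octahydrocyclodeca[b]furan-2(3H)-one (6-epimer of 30) | C=C1C(=O)O[C@@H]2C[C@@H](C)CCC/C(CO[Si](C)(C)C(C)(C)C)=C\[C@H](O)[C@@H]12
F2 | step 4 | tert-butyldimethyl{[(2Z)-2-(tributylstannyl)-3-(trimethylsilyl)prop-2-en-1-yl]oxy}silane | C[Si](C)(C)/C=C(\[Sn](CCCC)(CCCC)CCCC)CO[Si](C)(C)C(C)(C)C
F3 | step 4 | tert-butyl{[(2Z)-2-iodo-3-(trimethylsilyl)prop-2-en-1-yl]oxy}dimethylsilane | C[Si](C)(C)/C=C(\I)CO[Si](C)(C)C(C)(C)C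
F4 | step 4 | [(4S)-6,6-dimethoxy-4-methylhexyl]zinc bromide | COC(OC)C[C@@H](C)CCC[Zn]Br
F0 | step 20 | none | none
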